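## The problem

Compound 33 (CNP0252711.1) is a spiro sesquineolignan. Labels used throughout: ring B is the oxolane O1–C2–C3–C4–C5, in which C2 carries the 4-hydroxy-3-methoxyphenyl group, C3 the hydroxymethyl carbon C9, and C5 the side-chain carbon C8. C8 bears the aryl ether to a dihydroconiferyl unit and hydroxymethyl C10. Ring A is the cyclohexadienone C4–C2'=C3'(OMe)–C4'(=O)–C5'=C6', joined to ring B at the spiro atom C4.

There are five stereocentres (2S, 3R, 4S, 5S, 8S). The C3 and C5 substituents are cis to each other and trans to the C2 aryl group, the C5–O1 and C8–OAr bonds are syn, and C2' lies on the face of the C3/C5 substituents while C6' lies on the open face. C4 is the hard centre: it is quaternary and stereogenic only because one arm of ring A carries the methoxy group. Only ring B can control it, because its C3 and C5 substituents flank C4 and cover one face.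

C2 is a para-oxygenated benzylic ether carbon. It ionises under acid, which allows a thermodynamic 2,3-trans setting early but forbids acid once ring A exists; with a free phenolate it can open ring B through a quinone methide. The cross-conjugated dienone suffers dienone–phenol rearrangement in acid and conjugate addition of the neighbouring C9 hydroxyl in base. The aryloxy group on C8 becomes a beta-leaving group as soon as C5 or C4 bears an enolisable carbonyl.

The feature that opens the problem is that C4 sits between two stereocentres in a five-membered ring, with the carbonyl C4' para to it. C4 can therefore be presented as an exocyclic methylene, and a four-carbon enol that bonds C6' to C4 and C3' to the methylene carbon C2' builds both arms of ring A with the oxygen in the right place. The C4 configuration then reduces to which face C6' takes.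

## Retrosynthesis

**Ring A oxidation level (no skeletal bond cut).** Target 33 is unmasked last from its fully silylated form 32, so that the free phenol and the three alcohols never meet base or oxidant. The methyl enol ether of 32 is cut at O–CH3 to the diosphenol 31, which comes from the hydroxy enone 29 by oxidation, and 29 from the enone 28 by enolate hydroxylation. This order is preferred to carrying a methoxy group in from the start because C3' is the only enolisable position of 28 (C4 has no hydrogen), so the oxygen enters at one site only. The forward steps must stay non-acidic and only weakly basic.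

**C5'–C6' (ring A closure).** The enone double bond of 28 is cut by a retro-aldol condensation to the keto aldehyde 27. The aldehyde at C4 cannot enolise and the methyl ketone can close only a six-membered ring, so the forward condensation has a single course. Compound 27 has no ring A at all, only two chains on C4.

**C4–C6' and C2'–C3' (key disconnection).** Compound 27 is cut to the 4-methylene oxolane 23 and the enol 25 by a retro-de Mayo operation: a formal [2+2] adduct of the enol and the alkene, opened by retro-aldol. The neighbouring cut, C4–C2' by a Robinson-type conjugate addition of a C4 aldehyde, would also attack the open face. It would however need an enolisable beta-alkoxy aldehyde on ring B (risk of ring opening) and a longer oxidation sequence afterwards. The photochemical cut never creates an enolate at C4 and puts C6', the arm without methoxy, on the open face as the target requires. Precursor 23 has one stereocentre and one ring fewer. The forward reaction must deliver face selectivity, head-to-tail orientation and bonding through the formyl end of 25.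

**O1–C2 (ring B closure).** Compound 23 is cut at the benzylic C–O bond to the 1,4-diol 22. Ionisation at C2 is easy and reversible, so both C2 epimers of 22 converge on the 2,3-trans oxolane. The alternative cut at O1–C5 would demand clean inversion at an allylic carbon next to the aryloxy group. Compound 22 is acyclic; the forward step needs only a mild acid that spares the silyl ethers.

**C5–C8 (second aldol).** Diol 22 comes from triol 21 by primary silylation, and 21 from the aldol adduct 20 by reduction, which removes the auxiliary and the acetate together. Compound 20 is cut at C5–C8 to the enal 12 and the aryloxyacetyl imide 19. An auxiliary-controlled syn glycolate aldol sets C5 and C8 in one step and in the required syn sense. The alternative, addition of a vinyl metal to an epimerisable alpha-aryloxy aldehyde, offers weaker control. The two fragments are of similar size, so the route is convergent here.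

**C4=CH2 and the aldehyde at C5.** Enal 12 is cut at the methylene group to the aldehyde 10 (alpha-methylenation), and 10 is traced to the terminal alkene 9 by oxidative cleavage. An allyl group is the simplest latent form of the C4–C5 unit and survives the first aldol.

**C2–C3 (first aldol).** Acetate 9 comes from 8 and diol 7, and these from the aldol adduct 6, which is cut at C2–C3 to imide 5 and aldehyde 2. The syn aldol sets C3 absolutely; the C2 carbinol configuration it also sets is not needed later but is defined. Imide 5 is made from 3 and 4, and aldehyde 2 from vanillin 1.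

**Aryl ether fragment.** Imide 19 is cut at the N-acyl bond to acid 16 and auxiliary 17. Acid 16 is cut at the silyl ether to 14, and 14 at the phenol O–CH2 bond to dihydroconiferyl alcohol 13.

**Enol.** Enol 25 is the hydrolysis product of the commercial acetal 24.

## Roads not taken

**Alternative 1: oxa-Michael closure of ring B.** The cut is O1–C5. In the forward step the C2 hydroxyl of the open-chain hydroxy acrylate A2 would add to C5 of its 2-aryloxyacrylate unit, giving the spiro oxolane A1 with an ester at C8 and ring A as a cyclohexene.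
- Merits: an ionic, scalable ring closure with no photochemistry, indifferent to the acrylate geometry.
- Weak points:
  - C4 must already exist in A2 as an acyclic all-carbon quaternary centre whose two ring A arms differ only in the position of one double bond, so the hardest centre is moved to where nothing controls it.
  - The acceptor is a donor-substituted acrylate whose beta carbon hangs on a quaternary carbon, so addition should be slow and reversible.
  - C8 is set by protonation of an ester enolate next to an epimerisable centre.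
  - Ring A arrives several oxidation levels below the methoxy dienone.
- Comparison: this road is better in the robustness of the ring closure and avoids light. The chosen plan sets against it auxiliary-controlled C5 and C8, a face-controlled C4, and a ring A that is one hydroxylation and one oxidation from its final state.

**Alternative 2: palladium (3+2) annulation of a quinone methide.** The cuts are O1–C5 and C3–C4. Zerovalent palladium would open the vinyl oxirane A5 to an alkoxide carrying an allyl-palladium unit. The alkoxide adds to the methide carbon of the quinone methide A4, and the para carbon of the resulting phenolate attacks the allyl unit, giving the spirodienone A3 with vinyl on C3.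
- Merits: by far the most convergent road. Ring B and the dienone form in one step and ring A needs no later oxidation.
- Weak points:
  - A4 has one ortho substituent and no bulky groups, unlike the hindered quinone methides on which such annulations are known, and should hydrate or oligomerise.
  - The configuration of C4 depends on which rotamer of the unsymmetrical ring reacts, and nothing distinguishes methoxy on the left from methoxy on the right.
  - C3, C4 and C5 are set together through a fluxional allyl terminus.
  - The vinyl group must later be degraded to hydroxymethyl beside the dienone and its enol ether.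
- Comparison: this road wins clearly on step count. The chosen plan sets against it control of C4 by face selection on a rigid ring, stable intermediates, and the correct oxidation level at C9 from the first aldol.

**Alternative 3: Prins–pinacol spirocyclisation.** The cuts are O1–C2, C2–C3 and C4–C5. Under SnCl4 the silylated vanillin A7 and the allylic diol A8 would form an oxocarbenium ion at C2. The C3=C4 alkene attacks it, and migration of C5 to the new cation at C4 contracts the first-formed six-membered ring, giving A6, a spiro oxolane with a ketone at C6'. The alkene geometry and the carbinol configuration of A8 were left open.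
- Merits: three bonds, ring B and the quaternary centre in one thermal step with chair-type stereocontrol, vanillin used directly.
- Weak points:
  - The carbonyl lands at C6', next to the spiro atom, while the target needs it at C4'. A 1,3-transposition plus two double bonds and the methoxy group make a long ring A endgame.
  - The chair transition state would be expected to favour a 2,5-cis oxolane, whereas the target is 2,5-trans.
  - The electron-rich oxocarbenium ion is a weak electrophile, and the benzylic C2–O1 bond of the product can re-ionise under SnCl4.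
  - A8 needs a tertiary carbinol and a trisubstituted alkene of defined geometry.
- Comparison: this road is better in convergence at ring B and is thermal. The chosen plan sets against it a carbonyl born at C4' and a C2/C5 relationship that its own ring closure delivers.

Key step: step 17

**Abbreviations.** TBS = tert-butyldimethylsilyl; TIPS = triisopropylsilyl; G = 3-methoxy-4-(triisopropylsilyloxy)phenyl; OD = 2-methoxy-4-[3-(tert-butyldimethylsilyloxy)propyl]phenoxy.

**Assumption (chemistry).** Enol 25 self-condenses on storage, so it is taken to be used at once as a dried solution after hydrolysis of 24. TIPS is chosen for the phenol because a phenolic TBS ether may not survive the mildly basic steps.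

## Route

Step 1
Reactants: 1 vanillin
Product: 2 3-methoxy-4-(triisopropylsilyloxy)benzaldehyde
Conditions: TIPSCl, imidazole, DMF, rt
Reagents that add atoms: triisopropylsilyl chloride, CC(C)[Si](Cl)(C(C)C)C(C)C
Why: Standard silylation of a phenol; the TIPS ether tolerates hydride, amine bases and carbonate in later steps.

Step 2
Reactants: 3 (S)-4-benzyloxazolidin-2-one; 4 pent-4-enoyl chloride
Product: 5 (S)-4-benzyl-3-(pent-4-enoyl)oxazolidin-2-one
Conditions: n-BuLi, THF, −78 °C; then 4, −78 → 0 °C
Reagents that add atoms: none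
Why: N-Acylation of the lithiated oxazolidinone; the allyl terminus is the latent C4–C5 aldehyde.

Step 3
Reactants: 5 imide; 2 aldehyde
Product: 6 syn aldol adduct (2S,3S)-3-hydroxy-3-G-2-allylpropanoyl imide
Conditions: Bu2BOTf, i-Pr2NEt, CH2Cl2, −78 → 0 °C; then pH 7 buffer, MeOH, H2O2, 0 °C
Reagents that add atoms: none
Why: Evans syn aldol through the Z boron enolate and a chair transition state; the (S)-auxiliary fixes C3 (and the C2 carbinol) as in the known benzaldehyde case, and electron-rich aryl aldehydes are good partners.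

Step 4
Reactants: 6 aldol adduct
Product: 7 (1S,2R)-1-G-2-allylpropane-1,3-diol
Conditions: LiBH4, MeOH (1 equiv), Et2O, 0 °C
Reagents that add atoms: none
Why: Reductive removal of the auxiliary turns the imide carbonyl into the C9 alcohol without touching C3; the auxiliary is recovered.

Step 5
Reactants: 7 diol
Product: 8 primary TBS ether (C9–OTBS, free benzylic C2–OH)
Conditions: TBSCl (1.05 equiv), imidazole, CH2Cl2, 0 °C
Reagents that add atoms: tert-butyldimethylsilyl chloride, CC(C)(C)[Si](C)(C)Cl
Why: The primary hydroxyl is silylated much faster than the hindered benzylic secondary one.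

Step 6
Reactants: 8 alcohol
Product: 9 benzylic acetate
Conditions: Ac2O, pyridine, DMAP (cat.), CH2Cl2, rt
Reagents that add atoms: acetic anhydride, CC(=O)OC(C)=O
Why: The acetate keeps the C2 hydroxyl from forming a lactol with the coming aldehyde and is shed later by the same hydride that removes the second auxiliary.

Step 7
Reactants: 9 terminal alkene
Product: 10 aldehyde (1S,2R)-1-G-2-(TBS-oxymethyl)-4-oxobutyl acetate
Conditions: OsO4 (2 mol%), NaIO4 (4 equiv), 2,6-lutidine, dioxane–H2O 3:1, rt
Reagents that add atoms: sodium periodate, [Na+].[O-]I(=O)(=O)=O (terminal source of the aldehyde oxygen, relayed through osmium tetroxide, O=[Os](=O)(=O)=O)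
Why: Lemieux–Johnson cleavage is chosen over ozone because it leaves the electron-rich arene alone; lutidine suppresses over-oxidation.

Step 8
Reactants: 10 aldehyde
Product: 12 enal (2-substituted acrolein with C4=CH2 and C5 as CHO), via Mannich base 11 (not isolated)
Conditions: Me2N=CH2 I (N,N-dimethylmethyleneiminium iodide), Et3N, CH2Cl2, rt
Reagents that add atoms: N,N-dimethylmethyleneiminium iodide, C=[N+](C)C.[I-]
Why: Mannich reaction at the only alpha-CH2 followed by loss of dimethylamine is the standard alpha-methylenation of aldehydes; the mild amine base should leave the C3 stereocentre and the acetate untouched.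

Step 9
Reactants: 13 dihydroconiferyl alcohol
Product: 14 2-[4-(3-hydroxypropyl)-2-methoxyphenoxy]acetic acid
Conditions: BrCH2CO2H, NaOH (aq), 80 °C; then HCl to pH 2
Reagents that add atoms: bromoacetic acid, OC(=O)CBr
Why: Williamson synthesis of an aryloxyacetic acid; in aqueous hydroxide only the phenol is ionised, so the aliphatic alcohol is not alkylated.

Step 10
Reactants: 14 hydroxy acid
Product: 16 2-[2-methoxy-4-(3-TBS-oxypropyl)phenoxy]acetic acid, via bis-silylated ester 15 (not isolated)
Conditions: TBSCl (2.5 equiv), imidazole, DMF, rt; then K2CO3, THF–H2O, rt; citric acid to pH 4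
Reagents that add atoms: tert-butyldimethylsilyl chloride, CC(C)(C)[Si](C)(C)Cl
Why: Both hydroxyl and carboxyl are silylated, and the labile silyl ester is hydrolysed selectively in the basic work-up.

Step 11
Reactants: 16 acid; 17 (R)-4-benzyloxazolidin-2-one
Product: 19 (R)-4-benzyl-3-(aryloxyacetyl)oxazolidin-2-one, via pivalic mixed anhydride 18 (not isolated)
Conditions: PivCl, Et3N, THF, −20 °C; then 17, LiCl, rt
Reagents that add atoms: none
Why: Mixed-anhydride N-acylation; the oxazolidinone attacks the unhindered aryloxyacetyl carbonyl rather than the pivaloyl one.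

Step 12
Reactants: 19 glycolate imide; 12 enal
Product: 20 syn glycolate aldol adduct (2R,3S at C8 and C5)
Conditions: Bu2BOTf, i-Pr2NEt, CH2Cl2, −78 → 0 °C; then pH 7 buffer, MeOH, H2O2, 0 °C
Reagents that add atoms: none
Why: Evans syn glycolate aldol; the Z boron enolate of the aryloxyacetyl imide adds to the alpha-branched enal through a chair transition state, and the (R)-auxiliary sets C8 and C5 syn with the required absolute sense, overriding the remote C3 centre.

Step 13
Reactants: 20 aldol adduct
Product: 21 triol (free C2, C5 and C10 hydroxyls; C9–OTBS)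
Conditions: LiBH4 (5 equiv), MeOH (5 equiv), THF, 0 °C → rt
Reagents that add atoms: none
Why: Lithium borohydride reduces both the imide (to the C10 alcohol, auxiliary recovered) and the acetate ester, so one operation frees the benzylic hydroxyl needed for ring closure.

Step 14
Reactants: 21 triol
Product: 22 1,4-diol (C10–OTBS; free C2 and C5 hydroxyls)
Conditions: TBSCl (1.1 equiv), imidazole, CH2Cl2, 0 °C
Reagents that add atoms: tert-butyldimethylsilyl chloride, CC(C)(C)[Si](C)(C)Cl
Why: Only the primary hydroxyl reacts at low temperature beside one benzylic and one allylic secondary hydroxyl.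

Step 15
Reactants: 22 1,4-diol
Product: 23 (2S,3R,5S)-2-G-3-(TBS-oxymethyl)-4-methylidene-5-[(1S)-1-OD-2-TBS-oxyethyl]oxolane
Conditions: CSA (10 mol%), 4 Å MS, CH2Cl2, 0 °C → rt
Reagents that add atoms: none
Why: SN1 cyclodehydration: acid ionises only the para-silyloxybenzylic alcohol, the C5 hydroxyl closes the five-membered ring on the cation, and because this closure is reversible the aryl group settles trans to the C3 substituent; the C5–O bond is never broken, so C5 keeps its configuration.

Step 16
Reactants: 24 4,4-dimethoxybutan-2-one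
Product: 25 (Z)-4-hydroxybut-3-en-2-one
Conditions: 1 M H2SO4 (aq), rt; extraction into CH2Cl2, dried, used at once
Reagents that add atoms: water, O
Why: Acetal hydrolysis frees 3-oxobutanal, which exists as the hydrogen-bonded cis-enol in non-polar solution, the form needed for the photoreaction.

Step 17
Reactants: 23 methylene oxolane; 25 enol
Product: 27 keto aldehyde with formyl C6' and a 3-oxobutyl arm on quaternary C4 (4S), via spiro cyclobutanol 26 (not isolated)
Conditions: hν (medium-pressure Hg lamp, Pyrex, λ > 300 nm), 25 (10 equiv, in portions), degassed cyclohexane–CH2Cl2, 10 °C; then SiO2, rt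
Reagents that add atoms: none
Why: The excited hydrogen-bonded enol 25, irradiated beyond the absorption of the two aryl ether chromophores, adds to the exocyclic alkene of 23 as an enone adds to an alkene: C3' bonds first to the unsubstituted terminus C2', leaving a tertiary radical at C4 and an oxygen-stabilised radical at C6', and collapse of this 1,4-biradical gives the head-to-tail spiro cyclobutanol 26. The closest known reaction type is the de Mayo reaction of enolised 1,3-dicarbonyl compounds with 1,1-disubstituted alkenes. The only ring the step closes is this cyclobutane, formed by biradical recombination (a stepwise [2+2]) and opened again by strain-driven retro-aldol cleavage of the C6'–C3' bond, so no ring survives and 27 carries a formyl group and a 3-oxobutyl arm on C4. The one new stereocentre, C4, is set by the oxolane: the cis substituents on C3 and C5 flank the alkene and cover one face, so C6' bonds to C4 on the other face, which carries only the more remote C2 aryl group. Three selectivities are needed: face (secured by the C3/C5 substituents), head-to-tail orientation (secured by the tertiary radical at C4) and bonding through the formyl rather than the acetyl end of the enol (secured by sterics, since only the CH end can join the fully substituted C4 without creating two adjacent quaternary carbons). Because the new aldehyde has no alpha hydrogen, ring B cannot open by beta-elimination once the quaternary centre exists.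

Step 18
Reactants: 27 keto aldehyde
Product: 28 spiro enone (ring A: C4'=O, C5'=C6', saturated C2' and C3')
Conditions: pyrrolidine (0.3 equiv), AcOH (0.3 equiv), toluene, 60 °C
Reagents that add atoms: none
Why: Intramolecular aldol condensation of a 1,5-keto aldehyde; the aldehyde cannot enolise and only the methyl carbon can close a six-membered ring, and the buffered amine spares the silyl ethers and the benzylic ether.

Step 19
Reactants: 28 enone
Product: 29 3'-hydroxy enone (both C3' epimers)
Conditions: KN(SiMe3)2, THF, −78 °C; then 2-(phenylsulfonyl)-3-phenyloxaziridine, −78 °C; NH4Cl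
Reagents that add atoms: 2-(phenylsulfonyl)-3-phenyloxaziridine, O=S(=O)(c1ccccc1)N1OC1c1ccccc1
Why: Enolate hydroxylation with an N-sulfonyloxaziridine; C3' is the only enolisable position (C4 has no hydrogen), so the cross-conjugated enolate forms at one site, and the new C3' configuration is erased in step 20.

Step 20
Reactants: 29 hydroxy enone
Product: 31 diosphenol (3'-hydroxy-2',5'-dien-4'-one), via 3',4'-dione 30 (not isolated)
Conditions: Dess–Martin periodinane, NaHCO3, CH2Cl2, rt
Reagents that add atoms: none
Why: Dess–Martin oxidation of the alpha-hydroxy ketone gives the 1,2-dione, which enolises toward C2', its only enolisable carbon, to the conjugated diosphenol; bicarbonate keeps the medium non-acidic for the benzylic ether.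

Step 21
Reactants: 31 diosphenol
Product: 32 3'-methoxy dienone (fully silylated 33)
Conditions: MeI, K2CO3, acetone, rt
Reagents that add atoms: iodomethane, CI
Why: Diosphenols are acidic enols that are O-methylated under carbonate conditions; the phenol is protected and no other acidic hydroxyl is present.

Step 22
Reactants: 32 silylated dienone
Product: 33 CNP0252711.1
Conditions: Bu4NF–AcOH (1:1, 8 equiv), THF, 0 °C → rt
Reagents that add atoms: none
Why: Buffered fluoride removes the three alkyl TBS ethers and the phenolic TIPS ether without free alkoxide or phenolate, protecting the dienone from conjugate addition and ring B from quinone methide opening; no stereocentre is touched.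

## Compound list

1 | vanillin (4-hydroxy-3-methoxybenzaldehyde) | COc1cc(C=O)ccc1O | starting material
2 | 3-methoxy-4-(triisopropylsilyloxy)benzaldehyde | COc1cc(C=O)ccc1O[Si](C(C)C)(C(C)C)C(C)C | intermediate
3 | (S)-4-benzyloxazolidin-2-one | O=C1N[C@@H](Cc2ccccc2)CO1 | starting material
4 | pent-4-enoyl chloride | C=CCCC(Cl)=O | starting material
5 | (S)-4-benzyl-3-(pent-4-enoyl)oxazolidin-2-one | C=CCCC(=O)N1[C@@H](Cc2ccccc2)COC1=O | intermediate
6 | (4S)-4-benzyl-3-[(2S,3S)-3-hydroxy-3-G-2-(prop-2-en-1-yl)propanoyl]oxazolidin-2-one | C=CC[C@@H]([C@H](O)c1ccc(O[Si](C(C)C)(C(C)C)C(C)C)c(OC)c1)C(=O)N1[C@@H](Cc2ccccc2)COC1=O | intermediate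
7 | (1S,2R)-1-G-2-(prop-2-en-1-yl)propane-1,3-diol | C=CC[C@H](CO)[C@H](O)c1ccc(O[Si](C(C)C)(C(C)C)C(C)C)c(OC)c1 | intermediate
8 | (1S,2R)-1-G-2-[(TBS-oxy)methyl]pent-4-en-1-ol | C=CC[C@H](CO[Si](C)(C)C(C)(C)C)[C@H](O)c1ccc(O[Si](C(C)C)(C(C)C)C(C)C)c(OC)c1 | intermediate
9 | (1S,2R)-1-G-2-[(TBS-oxy)methyl]pent-4-en-1-yl acetate | C=CC[C@H](CO[Si](C)(C)C(C)(C)C)[C@H](OC(C)=O)c1ccc(O[Si](C(C)C)(C(C)C)C(C)C)c(OC)c1 | intermediate
10 | (1S,2R)-1-G-2-[(TBS-oxy)methyl]-4-oxobutyl acetate | O=CC[C@H](CO[Si](C)(C)C(C)(C)C)[C@H](OC(C)=O)c1ccc(O[Si](C(C)C)(C(C)C)C(C)C)c(OC)c1 | intermediate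
11 | (1S,2R)-1-G-2-[(TBS-oxy)methyl]-3-[(dimethylamino)methyl]-4-oxobutyl acetate (Mannich base, both C3 epimers, not isolated) | CN(C)CC(C=O)[C@H](CO[Si](C)(C)C(C)(C)C)[C@H](OC(C)=O)c1ccc(O[Si](C(C)C)(C(C)C)C(C)C)c(OC)c1 | intermediate
12 | (1S,2R)-1-G-2-[(TBS-oxy)methyl]-3-formylbut-3-en-1-yl acetate | C=C(C=O)[C@H](CO[Si](C)(C)C(C)(C)C)[C@H](OC(C)=O)c1ccc(O[Si](C(C)C)(C(C)C)C(C)C)c(OC)c1 | intermediate
13 | dihydroconiferyl alcohol (4-(3-hydroxypropyl)-2-methoxyphenol) | COc1cc(CCCO)ccc1O | starting material
14 | 2-[4-(3-hydroxypropyl)-2-methoxyphenoxy]acetic acid | COc1cc(CCCO)ccc1OCC(=O)O | intermediate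
15 | tert-butyldimethylsilyl 2-[2-methoxy-4-[3-(TBS-oxy)propyl]phenoxy]acetate (not isolated) | COc1cc(CCCO[Si](C)(C)C(C)(C)C)ccc1OCC(=O)O[Si](C)(C)C(C)(C)C | intermediate
16 | 2-[2-methoxy-4-[3-(TBS-oxy)propyl]phenoxy]acetic acid | COc1cc(CCCO[Si](C)(C)C(C)(C)C)ccc1OCC(=O)O | intermediate
17 | (R)-4-benzyloxazolidin-2-one | O=C1N[C@H](Cc2ccccc2)CO1 | starting material
18 | 2-[2-methoxy-4-[3-(TBS-oxy)propyl]phenoxy]acetic pivalic anhydride (not isolated) | COc1cc(CCCO[Si](C)(C)C(C)(C)C)ccc1OCC(=O)OC(=O)C(C)(C)C | intermediate
19 | (R)-4-benzyl-3-[2-(OD)acetyl]oxazolidin-2-one | COc1cc(CCCO[Si](C)(C)C(C)(C)C)ccc1OCC(=O)N1[C@H](Cc2ccccc2)COC1=O | intermediate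
20 | (4R)-4-benzyl-3-[(2R,3S,5R,6S)-6-acetoxy-2-(OD)-6-G-3-hydroxy-4-methylidene-5-[(TBS-oxy)methyl]hexanoyl]oxazolidin-2-one | C=C([C@H](CO[Si](C)(C)C(C)(C)C)[C@H](OC(C)=O)c1ccc(O[Si](C(C)C)(C(C)C)C(C)C)c(OC)c1)[C@H](O)[C@@H](Oc1ccc(CCCO[Si](C)(C)C(C)(C)C)cc1OC)C(=O)N1[C@H](Cc2ccccc2)COC1=O | intermediate
21 | (2S,3S,5R,6S)-2-(OD)-6-G-4-methylidene-5-[(TBS-oxy)methyl]hexane-1,3,6-triol | C=C([C@H](CO[Si](C)(C)C(C)(C)C)[C@H](O)c1ccc(O[Si](C(C)C)(C(C)C)C(C)C)c(OC)c1)[C@H](O)[C@H](CO)Oc1ccc(CCCO[Si](C)(C)C(C)(C)C)cc1OC | intermediate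
22 | (1S,2R,4S,5S)-5-(OD)-1-G-3-methylidene-6-(TBS-oxy)-2-[(TBS-oxy)methyl]hexane-1,4-diol | C=C([C@H](CO[Si](C)(C)C(C)(C)C)[C@H](O)c1ccc(O[Si](C(C)C)(C(C)C)C(C)C)c(OC)c1)[C@H](O)[C@H](CO[Si](C)(C)C(C)(C)C)Oc1ccc(CCCO[Si](C)(C)C(C)(C)C)cc1OC | intermediate
23 | (2S,3R,5S)-2-G-3-[(TBS-oxy)methyl]-4-methylidene-5-[(1S)-1-(OD)-2-(TBS-oxy)ethyl]oxolane | C=C1[C@H](CO[Si](C)(C)C(C)(C)C)[C@@H](c2ccc(O[Si](C(C)C)(C(C)C)C(C)C)c(OC)c2)O[C@@H]1[C@H](CO[Si](C)(C)C(C)(C)C)Oc1ccc(CCCO[Si](C)(C)C(C)(C)C)cc1OC | intermediate
24 | 4,4-dimethoxybutan-2-one | CC(=O)CC(OC)OC | starting material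
25 | (Z)-4-hydroxybut-3-en-2-one (enol of 3-oxobutanal) | CC(=O)/C=C\O | intermediate
26 | spiro cyclobutanol photoadduct: oxolane of 23 with C4 spiro to a 3-acetyl-2-hydroxycyclobutane (C4–C6'(OH) bond anti to the C3 and C5 substituents; acetyl and hydroxyl centres unassigned; not isolated) | CC(=O)C1C[C@]2(C1O)[C@H](CO[Si](C)(C)C(C)(C)C)[C@@H](c1ccc(O[Si](C(C)C)(C(C)C)C(C)C)c(OC)c1)O[C@@H]2[C@H](CO[Si](C)(C)C(C)(C)C)Oc1ccc(CCCO[Si](C)(C)C(C)(C)C)cc1OC | intermediate
27 | (2S,3R,4S,5S)-2-G-3-[(TBS-oxy)methyl]-4-(3-oxobutyl)-5-[(1S)-1-(OD)-2-(TBS-oxy)ethyl]oxolane-4-carbaldehyde | CC(=O)CC[C@]1(C=O)[C@H](CO[Si](C)(C)C(C)(C)C)[C@@H](c2ccc(O[Si](C(C)C)(C(C)C)C(C)C)c(OC)c2)O[C@@H]1[C@H](CO[Si](C)(C)C(C)(C)C)Oc1ccc(CCCO[Si](C)(C)C(C)(C)C)cc1OC | intermediate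
28 | spiro enone: (2S,3R,4S,5S)-oxolane of 27 with C4 spiro to cyclohex-5'-en-4'-one (C2', C3' saturated) | O=C1CC[C@]2(C=C1)[C@H](CO[Si](C)(C)C(C)(C)C)[C@@H](c1ccc(O[Si](C(C)C)(C(C)C)C(C)C)c(OC)c1)O[C@@H]2[C@H](CO[Si](C)(C)C(C)(C)C)Oc1ccc(CCCO[Si](C)(C)C(C)(C)C)cc1OC | intermediate
29 | 3'-hydroxy derivative of 28 (both C3' epimers) | O=C1C(O)C[C@]2(C=C1)[C@H](CO[Si](C)(C)C(C)(C)C)[C@@H](c1ccc(O[Si](C(C)C)(C(C)C)C(C)C)c(OC)c1)O[C@@H]2[C@H](CO[Si](C)(C)C(C)(C)C)Oc1ccc(CCCO[Si](C)(C)C(C)(C)C)cc1OC | intermediate
30 | 3',4'-dione (cyclohex-5'-ene-3',4'-dione spiro at C4; not isolated) | O=C1C(=O)C[C@]2(C=C1)[C@H](CO[Si](C)(C)C(C)(C)C)[C@@H](c1ccc(O[Si](C(C)C)(C(C)C)C(C)C)c(OC)c1)O[C@@H]2[C@H](CO[Si](C)(C)C(C)(C)C)Oc1ccc(CCCO[Si](C)(C)C(C)(C)C)cc1OC | intermediate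
31 | diosphenol: 3'-hydroxycyclohexa-2',5'-dien-4'-one spiro at C4 (4S) | OC1=C[C@]2(C=CC1=O)[C@H](CO[Si](C)(C)C(C)(C)C)[C@@H](c1ccc(O[Si](C(C)C)(C(C)C)C(C)C)c(OC)c1)O[C@@H]2[C@H](CO[Si](C)(C)C(C)(C)C)Oc1ccc(CCCO[Si](C)(C)C(C)(C)C)cc1OC | intermediate
32 | fully silylated target: 3'-methoxycyclohexa-2',5'-dien-4'-one spiro at C4 (2S,3R,4S,5S; side chain 1S) | COC1=C[C@]2(C=CC1=O)[C@H](CO[Si](C)(C)C(C)(C)C)[C@@H](c1ccc(O[Si](C(C)C)(C(C)C)C(C)C)c(OC)c1)O[C@@H]2[C@H](CO[Si](C)(C)C(C)(C)C)Oc1ccc(CCCO[Si](C)(C)C(C)(C)C)cc1OC | intermediate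
33 | CNP0252711.1: (2S,3R,4S,5S)-2-(4-hydroxy-3-methoxyphenyl)-3-(hydroxymethyl)-5-[(1S)-2-hydroxy-1-[4-(3-hydroxypropyl)-2-methoxyphenoxy]ethyl]oxolane, C4 spiro to 3'-methoxycyclohexa-2',5'-dien-4'-one | COC1=C[C@]2(C=CC1=O)[C@H](CO)[C@@H](c1ccc(O)c(OC)c1)O[C@@H]2[C@H](CO)Oc1ccc(CCCO)cc1OC | target

## Step count and risks

Total: 22 steps. Longest linear sequence: 17 steps (1, 3–8, 12–15, 17–22).

**Step 17 (key step).** Most likely failures:
- The hindered 1,1-disubstituted alkene adds slowly while the enol is used up by self-condensation.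
- Orientation leaks to head-to-head adducts or to bonding through the acetyl end.
- Facial selectivity erodes in the biradical closure.
- The keto aldehyde suffers secondary Norrish cleavage on prolonged irradiation.

Fallback, a thermal Robinson-type sequence that sets out from 23 and returns at 32:
- Hydroboration of the exocyclic alkene with 9-BBN and oxidative work-up would give the 4-(hydroxymethyl)oxolane F1.
- Dess–Martin oxidation would give the enolisable oxolane-4-carbaldehyde F2.
- Amine-catalysed Michael addition of F2 to but-3-en-2-one brings the 3-oxobutyl arm to the open face and gives the C4-epimeric keto aldehyde F3.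
- Aldol condensation gives the spiro enone F4, whose double bond now lies in the arm that is to carry the methoxy group.
- Nucleophilic epoxidation (t-BuOOH, DBU) gives the epoxy ketone F5.
- Methoxide opening at C3' with loss of water gives the 3'-methoxy enone F6.
- Dehydrogenation across C5'–C6' with 2-iodoxybenzoic acid gives 32.

This is two steps longer and passes through an aldehyde whose enolate could open ring B, which is why it is the reserve and not the plan.

**Step 15.** Most likely failures:
- The C2 cation loses a proton to a styrene instead of being trapped.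
- A primary TBS ether is lost under acid.
- Equilibration to the 2,3-trans isomer is incomplete.

Fallback, a base-triggered quinone methide closure that sets out from 20 and returns at 23:
- NaBH4 in wet THF removes the auxiliary but keeps the acetate, giving the diol acetate F7.
- Primary silylation gives the acetate F8.
- One equivalent of Bu4NF at low temperature cleaves only the phenolic silyl ether. The phenolate expels the benzylic acetate, and the quinone methide is trapped by the C5 hydroxyl to give the phenolic oxolane F9.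
- TIPSCl and imidazole return 23.

**Step 21 (with step 20).** Most likely failures: C-methylation at C2' competes with O-methylation, or the dione is over-oxidised or cleaved before it enolises. Fallback, setting out from 29 and returning at 32: methylation of the secondary hydroxyl with MeOTf and 2,6-di-tert-butylpyridine gives the saturated 3'-methoxy enone F10, and dehydrogenation across C2'–C3' with 2-iodoxybenzoic acid then gives 32 without ever forming the diosphenol.

**Step 22.** Most likely failures:
- A fluoride-generated alkoxide at C9 adds in conjugate fashion to C2' of the dienone.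
- The phenolate opens ring B through a quinone methide with loss of the C2 configuration.
- The phenolic silyl ether is removed incompletely.

Fallback, a two-stage unmasking that sets out from 32: HF·pyridine buffered with pyridine removes the three alkyl silyl ethers under acidic conditions and gives the phenol-protected triol F11. KHF2 in methanol then cleaves only the phenolic silyl ether under near-neutral conditions to reach 33.

## Further compounds

F1 | step 17 | [(2S,3R,4S,5S)-configured] 2-G-3-[(TBS-oxy)methyl]-4-(hydroxymethyl)-5-[(1S)-1-(OD)-2-(TBS-oxy)ethyl]oxolane (C3, C4, C5 substituents all cis) | OC[C@@H]1[C@H](CO[Si](C)(C)C(C)(C)C)[C@@H](c2ccc(O[Si](C(C)C)(C(C)C)C(C)C)c(OC)c2)O[C@@H]1[C@H](CO[Si](C)(C)C(C)(C)C)Oc1ccc(CCCO[Si](C)(C)C(C)(C)C)cc1OC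
F2 | step 17 | corresponding oxolane-4-carbaldehyde (C4–H, enolisable) | O=C[C@@H]1[C@H](CO[Si](C)(C)C(C)(C)C)[C@@H](c2ccc(O[Si](C(C)C)(C(C)C)C(C)C)c(OC)c2)O[C@@H]1[C@H](CO[Si](C)(C)C(C)(C)C)Oc1ccc(CCCO[Si](C)(C)C(C)(C)C)cc1OC
F3 | step 17 | C4 epimer of 27 (3-oxobutyl arm anti to the C3 and C5 substituents) | CC(=O)CC[C@@]1(C=O)[C@H](CO[Si](C)(C)C(C)(C)C)[C@@H](c2ccc(O[Si](C(C)C)(C(C)C)C(C)C)c(OC)c2)O[C@@H]1[C@H](CO[Si](C)(C)C(C)(C)C)Oc1ccc(CCCO[Si](C)(C)C(C)(C)C)cc1OC
F4 | step 17 | C4 epimer of 28 (ring A: C4'=O, C2'=C3', saturated C5' and C6') | O=C1CC[C@@]2(C=C1)[C@H](CO[Si](C)(C)C(C)(C)C)[C@@H](c1ccc(O[Si](C(C)C)(C(C)C)C(C)C)c(OC)c1)O[C@@H]2[C@H](CO[Si](C)(C)C(C)(C)C)Oc1ccc(CCCO[Si](C)(C)C(C)(C)C)cc1OC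
F5 | step 17 | 2',3'-epoxy ketone of F4 (epoxide face unassigned) | O=C1CC[C@@]2(C3OC13)[C@H](CO[Si](C)(C)C(C)(C)C)[C@@H](c1ccc(O[Si](C(C)C)(C(C)C)C(C)C)c(OC)c1)O[C@@H]2[C@H](CO[Si](C)(C)C(C)(C)C)Oc1ccc(CCCO[Si](C)(C)C(C)(C)C)cc1OC
F6 | step 17 | 5',6'-dihydro derivative of 32 (3'-methoxycyclohex-2'-en-4'-one spiro at C4) | COC1=C[C@]2(CCC1=O)[C@H](CO[Si](C)(C)C(C)(C)C)[C@@H](c1ccc(O[Si](C(C)C)(C(C)C)C(C)C)c(OC)c1)O[C@@H]2[C@H](CO[Si](C)(C)C(C)(C)C)Oc1ccc(CCCO[Si](C)(C)C(C)(C)C)cc1OC
F7 | step 15 | (1S,2R,4S,5S)-5-(OD)-1-G-4,6-dihydroxy-3-methylidene-2-[(TBS-oxy)methyl]hexyl acetate | C=C([C@H](CO[Si](C)(C)C(C)(C)C)[C@H](OC(C)=O)c1ccc(O[Si](C(C)C)(C(C)C)C(C)C)c(OC)c1)[C@H](O)[C@H](CO)Oc1ccc(CCCO[Si](C)(C)C(C)(C)C)cc1OC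
F8 | step 15 | (1S,2R,4S,5S)-5-(OD)-1-G-4-hydroxy-3-methylidene-6-(TBS-oxy)-2-[(TBS-oxy)methyl]hexyl acetate | C=C([C@H](CO[Si](C)(C)C(C)(C)C)[C@H](OC(C)=O)c1ccc(O[Si](C(C)C)(C(C)C)C(C)C)c(OC)c1)[C@H](O)[C@H](CO[Si](C)(C)C(C)(C)C)Oc1ccc(CCCO[Si](C)(C)C(C)(C)C)cc1OC
F9 | step 15 | free-phenol analogue of 23: (2S,3R,5S)-2-(4-hydroxy-3-methoxyphenyl)-3-[(TBS-oxy)methyl]-4-methylidene-5-[(1S)-1-(OD)-2-(TBS-oxy)ethyl]oxolane | C=C1[C@H](CO[Si](C)(C)C(C)(C)C)[C@@H](c2ccc(O)c(OC)c2)O[C@@H]1[C@H](CO[Si](C)(C)C(C)(C)C)Oc1ccc(CCCO[Si](C)(C)C(C)(C)C)cc1OC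
F10 | step 21 | 3'-O-methyl ether of 29 (3'-methoxycyclohex-5'-en-4'-one spiro at C4; both C3' epimers) | O=C1C(OC)C[C@]2(C=C1)[C@H](CO[Si](C)(C)C(C)(C)C)[C@@H](c1ccc(O[Si](C(C)C)(C(C)C)C(C)C)c(OC)c1)O[C@@H]2[C@H](CO[Si](C)(C)C(C)(C)C)Oc1ccc(CCCO[Si](C)(C)C(C)(C)C)cc1OC
F11 | step 22 | phenolic TIPS ether of 33 (three alcohols free) | COC1=C[C@]2(C=CC1=O)[C@H](CO)[C@@H](c1ccc(O[Si](C(C)C)(C(C)C)C(C)C)c(OC)c1)O[C@@H]2[C@H](CO)Oc1ccc(CCCO)cc1OC
A1 | alternative 1 | spiro oxolane with ethyl ester at C8 and ring A as cyclohexene | C1CCC=C[C@]12[C@H](CO[Si](C)(C)C(C)(C)C)[C@@H](c1ccc(O[Si](C)(C)C(C)(C)C)c(OC)c1)O[C@@H]2[C@H](C(=O)OCC)Oc1ccc(CCCO[Si](C)(C)C(C)(C)C)cc1OC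
A2 | alternative 1 | open-chain hydroxy 2-aryloxyacrylate (acrylate geometry open) | C1CCC=C[C@]1(C=C(Oc2ccc(CCCO[Si](C)(C)C(C)(C)C)cc2OC)C(=O)OCC)[C@H](CO[Si](C)(C)C(C)(C)C)[C@H](O)c1ccc(O[Si](C)(C)C(C)(C)C)c(OC)c1
A3 | alternative 2 | silylated spirodienone with vinyl on C3 | COC1=C[C@]2(C=CC1=O)[C@H](C=C)[C@@H](c1ccc(O[Si](C)(C)C(C)(C)C)c(OC)c1)O[C@@H]2[C@H](CO[Si](C)(C)C(C)(C)C)Oc1ccc(CCCO[Si](C)(C)C(C)(C)C)cc1OC
A4 | alternative 2 | 2-methoxy para-quinone methide carrying the C8 side chain on the methide carbon (methide geometry open) | COC1=CC(=C[C@H](CO[Si](C)(C)C(C)(C)C)Oc2ccc(CCCO[Si](C)(C)C(C)(C)C)cc2OC)C=CC1=O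
A5 | alternative 2 | (2R,3R)-2-[4-(tert-butyldimethylsilyloxy)-3-methoxyphenyl]-3-vinyloxirane (trans) | C=C[C@H]1O[C@@H]1c1ccc(O[Si](C)(C)C(C)(C)C)c(OC)c1
A6 | alternative 3 | spiro oxolane with ring A ketone at C6' | O=C1CCCC[C@@]12[C@H](CO[Si](C)(C)C(C)(C)C)[C@@H](c1ccc(O[Si](C)(C)C(C)(C)C)c(OC)c1)O[C@@H]2[C@H](CO[Si](C)(C)C(C)(C)C)Oc1ccc(CCCO[Si](C)(C)C(C)(C)C)cc1OC
A7 | alternative 3 | 4-(tert-butyldimethylsilyloxy)-3-methoxybenzaldehyde | COc1cc(C=O)ccc1O[Si](C)(C)C(C)(C)C
A8 | alternative 3 | allylic 1,2-diol: 1-[(1R,2S)-configured 2-(OD)-1-hydroxy-3-(TBS-oxy)propyl]-2-[2-(TBS-oxy)ethylidene]cyclohexan-1-ol (alkene geometry and ring carbinol configuration open) | OC1(CCCCC1=CCO[Si](C)(C)C(C)(C)C)[C@H](O)[C@H](CO[Si](C)(C)C(C)(C)C)Oc1ccc(CCCO[Si](C)(C)C(C)(C)C)cc1OC
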